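**The constants.** Read two constants from the earlier runs, a decay and a release, and carry the release to the new flasks.

| flask | starting material | reagent | protic impurity | temperature | remark | time |
|---|---|---|---|---|---|---|
| red | 0.095 M | 0.38 M | 0.038 M | 55 °C | run made earlier |  |
| violet | 0.14 M | 0.38 M | 0.038 M | 75 °C | run made earlier |  |
| blue | 0.19 M | 0.57 M | 0.038 M | 55 °C | run made earlier |  |
| zeta | 0.19 M | 0.380 M | 0.0380 M | 60 °C |  | 30 min |
| theta | 0.19 M | 0.380 M | 0.0380 M | 90 °C |  | 30 min |
| alpha | 0.19 M | 0.380 M | 0.0380 M |  | at 60 °C until 10 min, from then on at 90 °C | 30 min |

| run | time / min | target / % | starting material / % |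
|---|---|---|---|
| red | 1.33 | 13.3 | 18.5 |
| red | 2.50 | 24.3 | 13.2 |
| red | 5.00 | 35.3 | 5.8 |
| red | 10.0 | 43.1 | 2.3 |
| red | 20.0 | 47.7 | 1.1 |
| violet | 0.667 | 18.5 | 15.6 |
| violet | 2.50 | 27.1 | 2.3 |
| violet | 4.00 | 29.3 | 1.4 |
| violet | 6.00 | 31.9 | 1.2 |
| violet | 10.0 | 37.2 | 1.1 |
| blue | 4.00 | 41.4 | 6.7 |
| blue | 8.00 | 51.8 | 1.9 |
| blue | 10.0 | 53.5 | 1.1 |
| blue | 15.0 | 55.0 | 1.7 |
| blue | 20.0 | 56.8 | 0.1 |

(readings scatter by 0.5 percentage points)

- amounts and yields of target count crystals too
- given per volume of solution although it is solid: crystals
- steps under discussion: starting material <-> tautomer; starting material + reagent -> isomer of the product; reagent + tautomer -> target; crystals <-> target; starting material + protic impurity -> quenched substrate; starting material <-> dormant form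

- the flask with the highest amount of target, in percent of the starting material charged ("all alike" if they lie within 1.5 percentage points) (zeta / theta / alpha / all alike)
- final target, as a percentage of the starting material charged, in zeta
- final target, as a percentage of the starting material charged, in theta
- final target, as a percentage of the starting material charged, in alpha

**Fast rung.** In the red run, starting material falls from 18.5% to 5.8% between 1.33 min and 5.00 min, a halving time of 2.19 min. In the blue run, target gains 3.3 percentage points after 10.0 min, more than the 1.1% of starting material then present, which I read as a sign of a reservoir.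

**Slow rung.** Assume each protic impurity quenches one starting material. Call the charge minus quenched substrate, target and starting material the remainder, which lumps the reservoir with any other form, and treat its loss as pseudo-first-order: [remainder] falls as exp(−λt), with halving time ln(2)/λ. The release constant λ is the late target gain per minute over the mean remainder. The blue run has a remainder of 24.3%, giving 0.0136 /min at 55 °C. The violet run has 38.4%, giving 0.0343 /min at 75 °C.

**New flasks.** Scale ln λ linearly with temperature. This gives 0.0171 /min at 60 °C and 0.0687 /min at 90 °C, the release constant for hot work. My reckoning drains 40.1% of the reservoir in zeta, 87.3% in theta and, over its hot stretch, 74.7% in alpha. Take as cap the charge minus the quenched share. At 2.3% of starting material, target stands at 71.8% of the cap in the red run, but at 37.2% in the violet run. These runs differ in temperature and in starting material, and I assume the gap comes with the temperature. On that assumption I pick alpha, the cool start with the hot drain.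

**The forecast.** Reading “slow release from a dormant reservoir”, the forecast names alpha, with 60% in zeta, 43% in theta and 66% in alpha. Those yields are its own; my reckoning gives shares drained.

**The result.** Zeta gives 51.0%, theta 52.9% and alpha 59.8%, so alpha ends highest.

    starting material ⇌ tautomer (K = 1.51, k = 0.0507 /s, Ea = 76.0 kJ/mol, ΔH = −50.0 kJ/mol)
    starting material + reagent → isomer of the product (k = 0.00386 /M/s, Ea = 58.0 kJ/mol)
    reagent + tautomer → target (k = 0.0189 /M/s, Ea = 77.0 kJ/mol)
    crystals ⇌ target, rate k4*(cs4 - [target]) while solid is left; crystals form when [target] > cs4 (solubility = 6.00 mM, k = 0.687 /s)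
    starting material + protic impurity → quenched substrate (k = 0.242 /M/s, Ea = 46.0 kJ/mol)
    starting material ⇌ dormant form (K = 14.4, k = 0.00538 /s, Ea = 101 kJ/mol, ΔH = 4.00 kJ/mol)
    (constants at 60 °C)

Apply the release constant to the dormant form, 25.9% in alpha at 10.0 min, the change of temperature. The reckoning leaves 6.56% at 30 min, and alpha holds 7.31%. The neighbouring flask is alpha stopped at 20 min. There the reckoning leaves 13.0%, and that flask holds 13.7% of dormant form, with target at 54.9%.

The data come from a simulation from invented constants; the scatter is artificial.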